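The biaryl is hidden as a lactone: the ring A phenol oxygen ortho to the biaryl bond and the benzylic carbon C9 of the ring B chain are joined as the O–C(=O) unit of a 6H-benzo[c]chromen-6-one. Ring B is then grown on the C3=C4 bond of a 3-nitrocoumarin that already carries ring A, its methoxy group and its nine-carbon chain. One flask operation (cycloaddition with 2,3-dimethoxybuta-1,3-diene, loss of HNO2, dehydrogenation) closes ring B with both oxygens in place. Lactone reduction and a Wittig reaction later turn the bridge carbon into the second chain, and both chains are finished together.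

Key step: step 4

Remarks on the chemistry:
- The target has no stereocentre, and its biaryl axis carries only two ortho substituents and rotates freely, so racemic or isomeric intermediates are acceptable.
- 2,3-Dimethoxybuta-1,3-diene is taken as a purchased reagent.
- The chain-end oxygens are carried as benzyl ethers, so that one hydrogenation saturates the alkene and frees both alcohols.

Step 1
Reactants: 1 non-8-en-1-ol
Product: 2 benzyl non-8-en-1-yl ether
Conditions: NaH, BnBr, Bu4NI (cat.), THF, 0 °C → rt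
Reagents that add atoms: benzyl bromide, BrCc1ccccc1
Why: Williamson ether synthesis on an unhindered primary alkoxide gives an ether that survives every later step until the hydrogenolysis.

Step 2
Reactants: 2 benzyl non-8-en-1-yl ether; 3 5-bromo-2-hydroxy-3-methoxybenzaldehyde
Product: 5 5-[9-(benzyloxy)nonyl]-2-hydroxy-3-methoxybenzaldehyde, via B-alkyl-9-BBN borane 4 (not isolated)
Conditions: 9-BBN-H (slightly less than 2), THF, 0 °C → rt; then 3, PdCl2(dppf) (5 mol %), aq. K3PO4 (3 equiv), DMF, 60 °C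
Reagents that add atoms: none
Why: Anti-Markovnikov hydroboration of the terminal alkene followed by B-alkyl Suzuki–Miyaura coupling at the only C–Br bond should attach the nine-carbon chain para to the phenol, the dppf ligand favouring reductive elimination over β-hydride elimination and the slight excess of alkene leaving no B–H to reduce the aldehyde.

Step 3
Reactants: 5 5-[9-(benzyloxy)nonyl]-2-hydroxy-3-methoxybenzaldehyde; 6 ethyl nitroacetate
Product: 8 6-[9-(benzyloxy)nonyl]-8-methoxy-3-nitro-2H-chromen-2-one, via nitroacrylate ester 7 (not isolated)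
Conditions: piperidine (cat.), AcOH (cat.), toluene, Dean–Stark, reflux
Reagents that add atoms: none
Why: Knoevenagel condensation of the aldehyde with the acidic CH2 of the nitroacetate, followed by lactonisation of the ortho phenol onto the ethyl ester, is the standard entry to 3-nitrocoumarins.

Step 4
Reactants: 8 6-[9-(benzyloxy)nonyl]-8-methoxy-3-nitro-2H-chromen-2-one; 9 2,3-dimethoxybuta-1,3-diene
Product: 12 2-[9-(benzyloxy)nonyl]-4,8,9-trimethoxy-6H-benzo[c]chromen-6-one, via cis-fused nitro cycloadduct 10 (not isolated), via dihydrobenzochromenone 11 (not isolated)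
Conditions: 9 (4 equiv), toluene (concentrated), sealed tube, 100 °C; then DBU (1.2 equiv), rt; then DDQ (1.5 equiv), rt
Reagents that add atoms: none
Why: The nitro group and the lactone carbonyl make C3=C4 of 8 a strongly electron-poor 2π partner, which should add suprafacially to the s-cis form of the electron-rich diene in a concerted normal-demand (4+2) cycloaddition to give the cis-fused adduct 10; DBU then removes HNO2 by β-elimination to give 11, and DDQ takes away the last two hydrogens. The closest known reaction type is the Diels–Alder benzannulation of 3-nitrocoumarins with 2,3-disubstituted butadienes, followed by nitrous acid elimination and dehydrogenation to 6H-benzo[c]chromen-6-ones. Ring B, a six-membered carbocycle, is closed by an intermolecular cycloaddition that forms both new C–C bonds (C6a–C7 and C10a–C10) at once. The two stereocentres of 10 (C6a and C10a, cis because the addition is suprafacial on a ring-constrained alkene) are erased on aromatisation, so no stereocontrol is required. The step needs only chemoselectivity for the nitro-activated double bond, which is the sole electron-poor alkene present; the site of annulation is fixed by the existing C4–C4a bond of the coumarin, the symmetrical diene leaves no regiochemical choice, and any cyclic nitronate formed by a competing hetero-Diels–Alder pathway is expected to rearrange to 10 on heating.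

Step 5
Reactants: 12 2-[9-(benzyloxy)nonyl]-4,8,9-trimethoxy-6H-benzo[c]chromen-6-one
Product: 13 2-[9-(benzyloxy)nonyl]-4,8,9-trimethoxy-6H-benzo[c]chromen-6-ol (racemic lactol)
Conditions: i-Bu2AlH (1.2 equiv), CH2Cl2, −78 °C; aq. KNaC4H4O6 work-up
Reagents that add atoms: none
Why: Partial hydride reduction of the aryl lactone stops at the aluminium hemiacetal at low temperature, and the new hemiacetal carbon, formed without control as a racemate, is erased in step 8.

Step 6
Reactants: 14 8-bromooctan-1-ol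
Product: 15 benzyl 8-bromooctyl ether
Conditions: BnOC(=NH)CCl3, TfOH (cat.), CH2Cl2/cyclohexane, 0 °C → rt
Reagents that add atoms: benzyl 2,2,2-trichloroacetimidate, N=C(OCc1ccccc1)C(Cl)(Cl)Cl
Why: Acid-catalysed benzylation with the trichloroacetimidate avoids the alkoxide that would displace the primary bromide.

Step 7
Reactants: 15 benzyl 8-bromooctyl ether
Product: 16 [8-(benzyloxy)octyl]triphenylphosphonium bromide
Conditions: PPh3, MeCN, reflux
Reagents that add atoms: triphenylphosphine, c1ccc(cc1)P(c1ccccc1)c1ccccc1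
Why: SN2 quaternisation of triphenylphosphine by a primary alkyl bromide is a routine phosphonium salt synthesis.

Step 8
Reactants: 13 2-[9-(benzyloxy)nonyl]-4,8,9-trimethoxy-6H-benzo[c]chromen-6-ol; 16 [8-(benzyloxy)octyl]triphenylphosphonium bromide
Product: 18 (Z)-5-[9-(benzyloxy)nonyl]-2'-[9-(benzyloxy)non-1-en-1-yl]-3,4',5'-trimethoxy-[1,1'-biphenyl]-2-ol (Z expected as the major isomer, some E tolerated), via phosphonium ylide 17 (not isolated)
Conditions: 16 (3 equiv), NaN(SiMe3)2 (2.9 equiv), THF, 0 °C; then 13, 0 °C → rt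
Reagents that add atoms: none
Why: Wittig olefination of the hydroxy-aldehyde tautomer of the lactol, one equivalent of ylide serving as base for the phenol, should open the bridge, and the alkene geometry is irrelevant because the double bond is hydrogenated in step 10.

Step 9
Reactants: 18 (Z)-5-[9-(benzyloxy)nonyl]-2'-[9-(benzyloxy)non-1-en-1-yl]-3,4',5'-trimethoxy-[1,1'-biphenyl]-2-ol
Product: 19 (Z)-5-[9-(benzyloxy)nonyl]-2'-[9-(benzyloxy)non-1-en-1-yl]-2,3,4',5'-tetramethoxy-1,1'-biphenyl
Conditions: MeI, K2CO3, DMF, rt → 40 °C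
Reagents that add atoms: iodomethane, CI
Why: Williamson O-methylation of the phenoxide caps the electron-rich phenol, which would otherwise interfere with the later oxidations and the organolithium addition.

Step 10
Reactants: 19 (Z)-5-[9-(benzyloxy)nonyl]-2'-[9-(benzyloxy)non-1-en-1-yl]-2,3,4',5'-tetramethoxy-1,1'-biphenyl
Product: 20 9,9'-(2,3,4',5'-tetramethoxy-[1,1'-biphenyl]-2',5-diyl)di(nonan-1-ol)
Conditions: H2 (1 atm), 10% Pd/C, EtOAc/EtOH, rt
Reagents that add atoms: none
Why: Heterogeneous catalytic hydrogenation should saturate the styrenyl double bond and hydrogenolyse both primary benzyl ethers in one operation, while the aryl methyl ethers are untouched.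

Step 11
Reactants: 20 9,9'-(2,3,4',5'-tetramethoxy-[1,1'-biphenyl]-2',5-diyl)di(nonan-1-ol)
Product: 21 9,9'-(2,3,4',5'-tetramethoxy-[1,1'-biphenyl]-2',5-diyl)dinonanal
Conditions: Dess–Martin periodinane (2.5 equiv), pyridine, CH2Cl2, 0 °C → rt
Reagents that add atoms: none
Why: Dess–Martin oxidation of primary alcohols stops at the aldehyde under neutral, anhydrous conditions.

Step 12
Reactants: 21 9,9'-(2,3,4',5'-tetramethoxy-[1,1'-biphenyl]-2',5-diyl)dinonanal; 22 1,3-dimethoxybenzene
Product: 24 9,9'-(2,3,4',5'-tetramethoxy-[1,1'-biphenyl]-2',5-diyl)bis[1-(2,6-dimethoxyphenyl)nonan-1-ol] (mixture of diastereomers), via 2,6-dimethoxyphenyllithium 23 (not isolated)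
Conditions: 22 (3 equiv), n-BuLi (2.8 equiv), THF, 0 °C → rt; then 21, −78 → 0 °C; H2O
Reagents that add atoms: none
Why: Directed ortho-lithiation between the two methoxy groups gives the aryllithium, whose 1,2-addition to both aldehydes forms the two carbinol carbons without stereocontrol, which does not matter because both are oxidised to ketones in step 13.

Step 13
Reactants: 24 9,9'-(2,3,4',5'-tetramethoxy-[1,1'-biphenyl]-2',5-diyl)bis[1-(2,6-dimethoxyphenyl)nonan-1-ol]
Product: 25 9,9'-(2,3,4',5'-tetramethoxy-[1,1'-biphenyl]-2',5-diyl)bis[1-(2,6-dimethoxyphenyl)nonan-1-one]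
Conditions: Dess–Martin periodinane (3 equiv), pyridine, CH2Cl2, rt
Reagents that add atoms: none
Why: Dess–Martin oxidation converts the secondary benzylic alcohols into aryl ketones, with pyridine as buffer to protect the acid-labile electron-rich benzylic carbinols.

Step 14
Reactants: 25 9,9'-(2,3,4',5'-tetramethoxy-[1,1'-biphenyl]-2',5-diyl)bis[1-(2,6-dimethoxyphenyl)nonan-1-one]
Product: 26 9,9'-(2,3,4',5'-tetrahydroxy-[1,1'-biphenyl]-2',5-diyl)bis[1-(2,6-dihydroxyphenyl)nonan-1-one] (CNP0305015.0)
Conditions: BBr3 (16 equiv), CH2Cl2, −78 °C → rt, under Ar; then H2O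
Reagents that add atoms: none
Why: Lewis-acid ether cleavage by BBr3 (bromide attack at methyl after O–B coordination) should remove all eight aryl methyl groups, the ethers ortho to the ketones being assisted by chelation, and argon protects the catechols from air oxidation.

Compound list
1 | non-8-en-1-ol | C=CCCCCCCCO | starting material
2 | benzyl non-8-en-1-yl ether | C=CCCCCCCCOCc1ccccc1 | intermediate
3 | 5-bromo-2-hydroxy-3-methoxybenzaldehyde | COc1cc(Br)cc(C=O)c1O | starting material
4 | 9-[9-(benzyloxy)nonyl]-9-borabicyclo[3.3.1]nonane | C(CCCCCCCCOCc1ccccc1)B1C2CCCC1CCC2 | intermediate (not isolated)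
5 | 5-[9-(benzyloxy)nonyl]-2-hydroxy-3-methoxybenzaldehyde | COc1cc(CCCCCCCCCOCc2ccccc2)cc(C=O)c1O | intermediate
6 | ethyl nitroacetate | CCOC(=O)C[N+](=O)[O-] | starting material
7 | ethyl (E)-3-{5-[9-(benzyloxy)nonyl]-2-hydroxy-3-methoxyphenyl}-2-nitroprop-2-enoate | CCOC(=O)/C(=C\c1cc(CCCCCCCCCOCc2ccccc2)cc(OC)c1O)[N+](=O)[O-] | intermediate (not isolated)
8 | 6-[9-(benzyloxy)nonyl]-8-methoxy-3-nitro-2H-chromen-2-one | COc1cc(CCCCCCCCCOCc2ccccc2)cc2cc([N+](=O)[O-])c(=O)oc12 | intermediate
9 | 2,3-dimethoxybuta-1,3-diene | C=C(OC)C(OC)=C | starting material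
10 | cis-2-[9-(benzyloxy)nonyl]-4,8,9-trimethoxy-6a-nitro-6a,7,10,10a-tetrahydro-6H-benzo[c]chromen-6-one (racemic; nitro group and 10a-hydrogen on the same face; one enantiomer drawn) | O=C1Oc2c(OC)cc(CCCCCCCCCOCc3ccccc3)cc2[C@@H]4CC(OC)=C(OC)C[C@]14[N+](=O)[O-] | intermediate (not isolated)
11 | 2-[9-(benzyloxy)nonyl]-4,8,9-trimethoxy-7,10-dihydro-6H-benzo[c]chromen-6-one | COc1cc(CCCCCCCCCOCc3ccccc3)cc2c1OC(=O)C1=C2CC(OC)=C(OC)C1 | intermediate (not isolated)
12 | 2-[9-(benzyloxy)nonyl]-4,8,9-trimethoxy-6H-benzo[c]chromen-6-one | COc1cc(CCCCCCCCCOCc2ccccc2)cc2c1OC(=O)c1cc(OC)c(OC)cc12 | intermediate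
13 | 2-[9-(benzyloxy)nonyl]-4,8,9-trimethoxy-6H-benzo[c]chromen-6-ol (racemic at C6) | COc1cc(CCCCCCCCCOCc2ccccc2)cc2c1OC(O)c1cc(OC)c(OC)cc12 | intermediate
14 | 8-bromooctan-1-ol | OCCCCCCCCBr | starting material
15 | benzyl 8-bromooctyl ether | BrCCCCCCCCOCc1ccccc1 | intermediate
16 | [8-(benzyloxy)octyl]triphenylphosphonium bromide | [Br-].C(CCCCCCCOCc1ccccc1)[P+](c1ccccc1)(c1ccccc1)c1ccccc1 | intermediate
17 | [8-(benzyloxy)octylidene]triphenylphosphorane | C(CCCCCCCOCc1ccccc1)=P(c1ccccc1)(c1ccccc1)c1ccccc1 | intermediate (not isolated)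
18 | (Z)-5-[9-(benzyloxy)nonyl]-2'-[9-(benzyloxy)non-1-en-1-yl]-3,4',5'-trimethoxy-[1,1'-biphenyl]-2-ol | COc1cc(CCCCCCCCCOCc2ccccc2)cc(-c2cc(OC)c(OC)cc2/C=C\CCCCCCCOCc2ccccc2)c1O | intermediate
19 | (Z)-5-[9-(benzyloxy)nonyl]-2'-[9-(benzyloxy)non-1-en-1-yl]-2,3,4',5'-tetramethoxy-1,1'-biphenyl | COc1cc(CCCCCCCCCOCc2ccccc2)cc(-c2cc(OC)c(OC)cc2/C=C\CCCCCCCOCc2ccccc2)c1OC | intermediate
20 | 9,9'-(2,3,4',5'-tetramethoxy-[1,1'-biphenyl]-2',5-diyl)di(nonan-1-ol) | COc1cc(CCCCCCCCCO)cc(-c2cc(OC)c(OC)cc2CCCCCCCCCO)c1OC | intermediate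
21 | 9,9'-(2,3,4',5'-tetramethoxy-[1,1'-biphenyl]-2',5-diyl)dinonanal | COc1cc(CCCCCCCCC=O)cc(-c2cc(OC)c(OC)cc2CCCCCCCCC=O)c1OC | intermediate
22 | 1,3-dimethoxybenzene | COc1cccc(OC)c1 | starting material
23 | 2,6-dimethoxyphenyllithium | [Li]c1c(OC)cccc1OC | intermediate (not isolated)
24 | 9,9'-(2,3,4',5'-tetramethoxy-[1,1'-biphenyl]-2',5-diyl)bis[1-(2,6-dimethoxyphenyl)nonan-1-ol] (both carbinol carbons unassigned, mixture) | COc1cc(CCCCCCCCC(O)c2c(OC)cccc2OC)cc(-c2cc(OC)c(OC)cc2CCCCCCCCC(O)c2c(OC)cccc2OC)c1OC | intermediate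
25 | 9,9'-(2,3,4',5'-tetramethoxy-[1,1'-biphenyl]-2',5-diyl)bis[1-(2,6-dimethoxyphenyl)nonan-1-one] | COc1cc(CCCCCCCCC(=O)c2c(OC)cccc2OC)cc(-c2cc(OC)c(OC)cc2CCCCCCCCC(=O)c2c(OC)cccc2OC)c1OC | intermediate
26 | 9,9'-(2,3,4',5'-tetrahydroxy-[1,1'-biphenyl]-2',5-diyl)bis[1-(2,6-dihydroxyphenyl)nonan-1-one] (CNP0305015.0) | O=C(CCCCCCCCc1cc(O)c(O)c(-c2cc(O)c(O)cc2CCCCCCCCC(=O)c2c(O)cccc2O)c1)c1c(O)cccc1O | target

Total step count: 14.
Longest linear sequence: 12 steps (steps 1–5 and 8–14; steps 6 and 7 form the side branch to the phosphonium salt).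

Steps most likely to fail

Step 4 (key step). The electron-rich diene may engage the nitroalkene as a 4π heterodiene and give a cyclic nitronate, or oligomerise before the carbocyclic cycloaddition. The enol ether adduct may also hydrolyse before it is aromatised. The fallback keeps the lactone bridge but forms the biaryl bond with palladium; it sets out from borane 4 and comes back at 12. Borane 4 is coupled with purchased 4-bromo-2-methoxyphenol under the conditions of step 2 to give 4-[9-(benzyloxy)nonyl]-2-methoxyphenol F1. Steglich esterification with purchased 2-bromo-4,5-dimethoxybenzoic acid (DCC, DMAP, CH2Cl2) gives 4-[9-(benzyloxy)nonyl]-2-methoxyphenyl 2-bromo-4,5-dimethoxybenzoate F2. Intramolecular direct arylation (Pd(OAc)2 as divalent palladium precatalyst, PPh3, NaOAc, DMA, 130 °C) can reach only the free position ortho to the ester oxygen and should close the six-membered lactone ring to 12.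

Step 2. Under the basic coupling conditions the phenoxide makes the bromoarene electron-rich and may bind palladium or boron. Oxidative addition may then stall, so that protodeboronation and aldehyde reduction take over. The fallback sets out from 3 and comes back at 5. The phenol is masked (MOMCl, i-Pr2NEt, CH2Cl2) as 5-bromo-3-methoxy-2-(methoxymethoxy)benzaldehyde F3. B-alkyl Suzuki coupling with borane 4 gives 5-[9-(benzyloxy)nonyl]-3-methoxy-2-(methoxymethoxy)benzaldehyde F4, and aqueous HCl in THF removes the acetal to return 5.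

Step 14. Cleavage of the eight methyl ethers may stay incomplete, and the electron-rich polyphenol may degrade during long exposure to excess Lewis acid. The fallback sets out from dialdehyde 21 and comes back at target 26. Resorcinol is converted (MOMCl, i-Pr2NEt, CH2Cl2) into 1,3-bis(methoxymethoxy)benzene F5, which is lithiated (n-BuLi, THF, 0 °C) to 2,6-bis(methoxymethoxy)phenyllithium F6. Addition to 21 should give 9,9'-(2,3,4',5'-tetramethoxy-[1,1'-biphenyl]-2',5-diyl)bis{1-[2,6-bis(methoxymethoxy)phenyl]nonan-1-ol} F7. Dess–Martin oxidation then gives 9,9'-(2,3,4',5'-tetramethoxy-[1,1'-biphenyl]-2',5-diyl)bis{1-[2,6-bis(methoxymethoxy)phenyl]nonan-1-one} F8. HCl in MeOH removes the four acetals under mild conditions to give 9,9'-(2,3,4',5'-tetramethoxy-[1,1'-biphenyl]-2',5-diyl)bis[1-(2,6-dihydroxyphenyl)nonan-1-one] F9. A short BBr3 treatment then has to cleave only the four catechol methyl ethers to reach 26.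

Further compounds
F1 | step 4 | 4-[9-(benzyloxy)nonyl]-2-methoxyphenol | COc1cc(CCCCCCCCCOCc2ccccc2)ccc1O
F2 | step 4 | 4-[9-(benzyloxy)nonyl]-2-methoxyphenyl 2-bromo-4,5-dimethoxybenzoate | COc1cc(CCCCCCCCCOCc2ccccc2)ccc1OC(=O)c1cc(OC)c(OC)cc1Br
F3 | step 2 | 5-bromo-3-methoxy-2-(methoxymethoxy)benzaldehyde | COCOc1c(OC)cc(Br)cc1C=O
F4 | step 2 | 5-[9-(benzyloxy)nonyl]-3-methoxy-2-(methoxymethoxy)benzaldehyde | COCOc1c(OC)cc(CCCCCCCCCOCc2ccccc2)cc1C=O
F5 | step 14 | 1,3-bis(methoxymethoxy)benzene | COCOc1cccc(OCOC)c1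
F6 | step 14 | 2,6-bis(methoxymethoxy)phenyllithium | [Li]c1c(OCOC)cccc1OCOC
F7 | step 14 | 9,9'-(2,3,4',5'-tetramethoxy-[1,1'-biphenyl]-2',5-diyl)bis{1-[2,6-bis(methoxymethoxy)phenyl]nonan-1-ol} | COc1cc(CCCCCCCCC(O)c2c(OCOC)cccc2OCOC)cc(-c2cc(OC)c(OC)cc2CCCCCCCCC(O)c2c(OCOC)cccc2OCOC)c1OC
F8 | step 14 | 9,9'-(2,3,4',5'-tetramethoxy-[1,1'-biphenyl]-2',5-diyl)bis{1-[2,6-bis(methoxymethoxy)phenyl]nonan-1-one} | COc1cc(CCCCCCCCC(=O)c2c(OCOC)cccc2OCOC)cc(-c2cc(OC)c(OC)cc2CCCCCCCCC(=O)c2c(OCOC)cccc2OCOC)c1OC
F9 | step 14 | 9,9'-(2,3,4',5'-tetramethoxy-[1,1'-biphenyl]-2',5-diyl)bis[1-(2,6-dihydroxyphenyl)nonan-1-one] | COc1cc(CCCCCCCCC(=O)c2c(O)cccc2O)cc(-c2cc(OC)c(OC)cc2CCCCCCCCC(=O)c2c(O)cccc2O)c1OC
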